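**Retrosynthetic overview**
1. The only ring (14-membered) is closed last, at C3=C4, by an intramolecular Z-selective Horner–Wadsworth–Emmons reaction of aldehyde–phosphonate 21.
2. 21 comes from a visible-light Ni/photoredox deacylative alkenylation (C12–C13) of a limonene-derived methyl ketone, activated as dihydroquinazolinone 10, with the Z alkenyl iodide 19. The iodide carries the Z C11=C12 geometry.
3. 10 comes from (R)-limonene by C-10 alkylation (side chain) and ozonolytic opening of the ring alkene. Limonene C4 becomes the single stereocentre C1.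
4. 19 comes from pent-4-ynal by Zhao olefination (Z iodide), Zr-carboalumination/ethylene oxide (E alkene) and phosphonoacetate alkylation.
5. The coupling is run before the enoate exists, because a C-13 radical would cyclise 5-exo onto a C3=C4 enoate; the aldehyde stays masked as an acetal until then.

Assumption: pent-4-ynal, 4-bromo-2-methylbutan-2-ol and the Still–Gennari phosphonoacetate are bought. Centres formed without control and destroyed later (peroxy-acetal carbon of 6, aminal carbon of 10, C-2 of 19–21) are left undefined.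

**Route**

Step 1
Reactants: 1 (R)-(+)-limonene; 2 4-bromo-2-methylbutan-2-ol
Product: 5 2-methyl-6-[(1R)-4-methylcyclohex-3-en-1-yl]hept-6-en-2-ol, via 10-lithiolimonene 3 (not isolated), via lithium bromoalkoxide 4 (not isolated)
Conditions: 1 (excess), n-BuLi, TMEDA, hexane, 25 °C; then 4 (from 2 + n-BuLi, THF, −78 °C), −78 → 0 °C; H2O
Reagents that add atoms: none
Why: n-BuLi·TMEDA metalates limonene at the isopropenyl methyl to a symmetrical 2-substituted allyl-lithium, which displaces the primary bromide (SN2 allyl-anion alkylation) without touching C4, the bought R centre that becomes C1 of the target.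

Step 2
Reactants: 5 2-methyl-6-[(1R)-4-methylcyclohex-3-en-1-yl]hept-6-en-2-ol
Product: 8 (5R)-5-(6-hydroxy-6-methylhept-1-en-2-yl)-7,7-dimethoxyheptan-2-one, via hydroperoxy ketone 6 (not isolated), via keto aldehyde 7 (not isolated)
Conditions: O3 (1 equiv, Sudan Red 7B end point), CH2Cl2/MeOH 4:1, −78 °C; Me2S, −78 → 23 °C; then TsOH·H2O (5 mol %), 23 °C; NaHCO3
Reagents that add atoms: ozone [O-][O+]=O; methanol CO
Why: Criegee ozonolysis cleaves the electron-richer trisubstituted ring alkene before the 1,1-disubstituted one (as with limonene itself), and acid-catalysed acetalisation in methanol then converts only the aldehyde; the stereocentre is β to the aldehyde and cannot epimerise.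

Step 3
Reactants: 8 (5R)-5-(6-hydroxy-6-methylhept-1-en-2-yl)-7,7-dimethoxyheptan-2-one; 9 2-aminobenzamide
Product: 10 2-[(3R)-3-(2,2-dimethoxyethyl)-8-hydroxy-8-methyl-4-methylidenenonyl]-2-methyl-2,3-dihydroquinazolin-4(1H)-one
Conditions: NH4Cl (20 mol %), MeOH, 3 Å MS, 50 °C
Reagents that add atoms: none
Why: Cyclocondensation (aminal formation) of the methyl ketone with 2-aminobenzamide under weak acid in methanol, where exchange of the dimethyl acetal is degenerate; the new aminal centre is uncontrolled and is destroyed in step 8.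

Step 4
Reactants: 11 pent-4-ynal
Product: 12 (5Z)-6-iodohept-5-en-1-yne
Conditions: EtPPh3I, n-BuLi, THF, 0 °C; I2, −78 °C; NaHMDS, −20 °C; then 11, −78 → −20 °C
Reagents that add atoms: ethyltriphenylphosphonium iodide CC[P+](c1ccccc1)(c1ccccc1)c1ccccc1.[I-]; iodine II
Why: Stork–Zhao–Wittig olefination with the α-iodo ylide gives the (Z)-2-iodo-2-alkene (iodine cis to the chain) under kinetic control.

Step 5
Reactants: 12 (5Z)-6-iodohept-5-en-1-yne
Product: 15 (3E,7Z)-8-iodo-4-methylnona-3,7-dien-1-ol, via alkenylalane 13 (not isolated), via lithium alanate 14 (not isolated)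
Conditions: Me3Al, Cp2ZrCl2 (25 mol %), CH2Cl2, 0 → 23 °C; excess Me3Al evaporated; MeLi, THF/hexane, −78 °C; ethylene oxide, −78 → 0 °C; aq. Rochelle salt
Reagents that add atoms: trimethylaluminium C[Al](C)C; ethylene oxide C1CO1
Why: Negishi Zr-catalysed syn-carboalumination puts methyl on the internal alkyne carbon with Al cis to it (E alkene), and the derived alanate transfers the alkenyl group to ethylene oxide with retention; MeLi is taken up by aluminium before it can exchange with the alkenyl iodide.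

Step 6
Reactants: 15 (3E,7Z)-8-iodo-4-methylnona-3,7-dien-1-ol
Product: 16 (2Z,6E)-2,9-diiodo-6-methylnona-2,6-diene
Conditions: I2, PPh3, imidazole, CH2Cl2, 0 °C
Reagents that add atoms: iodine II
Why: Appel-type iodination of the primary homoallylic alcohol by SN2; alkenes and the alkenyl iodide are inert.

Step 7
Reactants: 16 (2Z,6E)-2,9-diiodo-6-methylnona-2,6-diene; 17 methyl 2-[bis(2,2,2-trifluoroethoxy)phosphoryl]acetate
Product: 19 methyl (5E,9Z)-2-[bis(2,2,2-trifluoroethoxy)phosphoryl]-10-iodo-6-methylundeca-5,9-dienoate, via sodium phosphonoacetate 18 (not isolated)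
Conditions: 17 (2.5 equiv), NaH, DMF, 0 °C; then 16, 23 → 40 °C
Reagents that add atoms: none
Why: SN2 C-alkylation of the stabilised phosphonoacetate anion by the primary iodide (excess 17 suppresses dialkylation, the alkenyl iodide does not react); the new C-2 centre is racemic and is lost in step 9.

Step 8
Reactants: 10 2-[(3R)-3-(2,2-dimethoxyethyl)-8-hydroxy-8-methyl-4-methylidenenonyl]-2-methyl-2,3-dihydroquinazolin-4(1H)-one; 19 methyl (5E,9Z)-2-[bis(2,2,2-trifluoroethoxy)phosphoryl]-10-iodo-6-methylundeca-5,9-dienoate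
Product: 21 methyl (5E,9Z,13R)-2-[bis(2,2,2-trifluoroethoxy)phosphoryl]-18-hydroxy-6,10,18-trimethyl-14-methylidene-13-(2-oxoethyl)nonadeca-5,9-dienoate, via coupled acetal 20 (not isolated)
Conditions: 10 (1.3 equiv), 4CzIPN (3 mol %), NiBr2·dme (10 mol %), dtbbpy (12 mol %), 2,6-lutidine, DMA, 450 nm LEDs, 25 °C; then 1 M HCl, THF, 0 → 23 °C
Reagents that add atoms: water O
Why: Proposed new method: excited 4CzIPN oxidises the aminal N–H of 10 (lutidine takes the proton) to an N-centred radical whose β-scission, driven by aromatisation to 2-methylquinazolin-4(3H)-one, releases the primary C-13 radical rather than a methyl radical; this radical is captured by the alkenyl–Ni(II) species formed from Ni(0) and the Z iodide of 19, and reductive elimination from Ni(III) forms C12–C13 with retention of the Z geometry while reduced 4CzIPN returns Ni(I) to Ni(0); the closest known reaction is the Ni/photoredox deacylative arylation of ketone-derived dihydroquinazolinones with aryl bromides, and to my knowledge the use of a stereodefined trisubstituted alkenyl iodide with an unactivated primary radical has not been shown; acid work-up then hydrolyses the acetal to the aldehyde.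

Step 9
Reactants: 21 methyl (5E,9Z,13R)-2-[bis(2,2,2-trifluoroethoxy)phosphoryl]-18-hydroxy-6,10,18-trimethyl-14-methylidene-13-(2-oxoethyl)nonadeca-5,9-dienoate
Product: 22 methyl (1Z,4R,7Z,11E)-4-(6-hydroxy-6-methylhept-1-en-2-yl)-7,11-dimethylcyclotetradeca-1,7,11-triene-1-carboxylate
Conditions: KHMDS (1.05 equiv), 18-crown-6, THF, −78 °C, slow addition of 21 (final 1 mM)
Reagents that add atoms: none
Why: Intramolecular Still–Gennari Horner–Wadsworth–Emmons olefination at high dilution, in which fast irreversible elimination from the bis(trifluoroethyl)phosphonate adduct gives the Z enoate (C2 cis to CO2Me), which is also the trans ring alkene preferred in a 14-membered ring.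

**Compound list**
1 | (R)-(+)-limonene | CC1=CC[C@@H](CC1)C(C)=C | starting material
2 | 4-bromo-2-methylbutan-2-ol | CC(C)(O)CCBr | starting material
3 | 10-lithiolimonene | CC1=CC[C@@H](CC1)C(=C)C[Li] | intermediate
4 | lithium 4-bromo-2-methylbutan-2-olate | CC(C)([O-])CCBr.[Li+] | intermediate
5 | 2-methyl-6-[(1R)-4-methylcyclohex-3-en-1-yl]hept-6-en-2-ol | CC1=CC[C@@H](CC1)C(=C)CCCC(C)(C)O | intermediate
6 | (5R)-7-hydroperoxy-5-(6-hydroxy-6-methylhept-1-en-2-yl)-7-methoxyheptan-2-one (major Criegee regioisomer) | CC(=O)CC[C@H](CC(OC)OO)C(=C)CCCC(C)(C)O | intermediate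
7 | (3R)-3-(6-hydroxy-6-methylhept-1-en-2-yl)-6-oxoheptanal | CC(=O)CC[C@H](CC=O)C(=C)CCCC(C)(C)O | intermediate
8 | (5R)-5-(6-hydroxy-6-methylhept-1-en-2-yl)-7,7-dimethoxyheptan-2-one | CC(=O)CC[C@H](CC(OC)OC)C(=C)CCCC(C)(C)O | intermediate
9 | 2-aminobenzamide | NC(=O)c1ccccc1N | starting material
10 | 2-[(3R)-3-(2,2-dimethoxyethyl)-8-hydroxy-8-methyl-4-methylidenenonyl]-2-methyl-2,3-dihydroquinazolin-4(1H)-one | CC1(CC[C@H](CC(OC)OC)C(=C)CCCC(C)(C)O)NC(=O)c2ccccc2N1 | intermediate
11 | pent-4-ynal | C#CCCC=O | starting material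
12 | (5Z)-6-iodohept-5-en-1-yne | C#CCC/C=C(\I)C | intermediate
13 | [(1E,5Z)-6-iodo-2-methylhepta-1,5-dien-1-yl]dimethylalane | C[Al](C)/C=C(\C)CC/C=C(\I)C | intermediate
14 | lithium [(1E,5Z)-6-iodo-2-methylhepta-1,5-dien-1-yl]trimethylalanate | [Li+].C[Al-](C)(C)/C=C(\C)CC/C=C(\I)C | intermediate
15 | (3E,7Z)-8-iodo-4-methylnona-3,7-dien-1-ol | OCC/C=C(\C)CC/C=C(\I)C | intermediate
16 | (2Z,6E)-2,9-diiodo-6-methylnona-2,6-diene | ICC/C=C(\C)CC/C=C(\I)C | intermediate
17 | methyl 2-[bis(2,2,2-trifluoroethoxy)phosphoryl]acetate | COC(=O)CP(=O)(OCC(F)(F)F)OCC(F)(F)F | starting material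
18 | sodium salt of 17 | [Na+].COC(=O)[CH-]P(=O)(OCC(F)(F)F)OCC(F)(F)F | intermediate
19 | methyl (5E,9Z)-2-[bis(2,2,2-trifluoroethoxy)phosphoryl]-10-iodo-6-methylundeca-5,9-dienoate | COC(=O)C(CC/C=C(\C)CC/C=C(\I)C)P(=O)(OCC(F)(F)F)OCC(F)(F)F | intermediate
20 | methyl (5E,9Z,13R)-2-[bis(2,2,2-trifluoroethoxy)phosphoryl]-13-(2,2-dimethoxyethyl)-18-hydroxy-6,10,18-trimethyl-14-methylidenenonadeca-5,9-dienoate | COC(=O)C(CC/C=C(\C)CC/C=C(/C)CC[C@H](CC(OC)OC)C(=C)CCCC(C)(C)O)P(=O)(OCC(F)(F)F)OCC(F)(F)F | intermediate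
21 | methyl (5E,9Z,13R)-2-[bis(2,2,2-trifluoroethoxy)phosphoryl]-18-hydroxy-6,10,18-trimethyl-14-methylidene-13-(2-oxoethyl)nonadeca-5,9-dienoate | COC(=O)C(CC/C=C(\C)CC/C=C(/C)CC[C@H](CC=O)C(=C)CCCC(C)(C)O)P(=O)(OCC(F)(F)F)OCC(F)(F)F | intermediate
22 | methyl (1Z,4R,7Z,11E)-4-(6-hydroxy-6-methylhept-1-en-2-yl)-7,11-dimethylcyclotetradeca-1,7,11-triene-1-carboxylate | C=C(CCCC(C)(C)O)[C@H]1C/C=C(\C(=O)OC)CC/C=C(\C)CC/C=C(/C)CC1 | target

**Step count and risks**
Total: 9 steps. Longest linear sequence: 6 (steps 4, 5, 6, 7, 8, 9 from pent-4-ynal); the limonene branch is 5.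

The three steps most likely to fail:

Step 8 (the proposed new coupling). Release of an unactivated primary radical may be slow, and 1,5-hydrogen shifts may compete with capture by nickel. The fallback uses known chemistry, sets out from keto acetal 8 and returns at coupled acetal 20. Haloform degradation of the methyl ketone (NaOBr, dioxane/H2O, 0 °C, buffered work-up) gives (4R)-4-(2,2-dimethoxyethyl)-9-hydroxy-9-methyl-5-methylidenedecanoic acid F1. This is converted into its N-hydroxyphthalimide ester F2 (NHPI, DIC, DMAP cat.) and coupled with iodide 19 by Ni-electrocatalytic decarboxylative alkenylation (Ni/bipyridine, sacrificial anode, DMF, constant current) to give 20. The acid work-up of step 8 then gives 21.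

Step 9 (macrocyclic Still–Gennari). Oligomers or an eroded Z:E ratio are possible in the ring-closing mode. The fallback sets out from keto acetal 8 and returns at target 22; it makes the enoate intermolecularly and closes the ring by a two-electron C12–C13 coupling, so that no C-13 radical meets the enoate. Condensation of 8 with N′-methylpicolinohydrazonamide gives the pre-aromatic triazoline F3, and Cu-mediated dehydroacylation of it gives (7S)-7-(2,2-dimethoxyethyl)-2-methyl-6-methylidenenon-8-en-2-ol F4 (same spatial arrangement, the descriptor changes only by the priority rules). Acetal hydrolysis gives (3S)-3-ethenyl-8-hydroxy-8-methyl-4-methylidenenonanal F5. Intermolecular Still–Gennari olefination of F5 with 19 (KHMDS, 18-crown-6, THF, −78 °C) gives the Z enoate, methyl (2Z,5S)-5-ethenyl-10-hydroxy-2-[(3E,7Z)-8-iodo-4-methylnona-3,7-dien-1-yl]-10-methyl-6-methylideneundec-2-enoate F6. Disiamylborane hydroborates only the monosubstituted vinyl group to the alkylborane F7 (drawn with the hydroxyl free). Intramolecular B-alkyl Suzuki–Miyaura coupling with the Z alkenyl iodide (PdCl2(dppf), AsPh3, Cs2CO3, DMF/THF/H2O, high dilution) closes the ring to 22.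

Step 5 (carboalumination/alanate/epoxide opening next to an alkenyl iodide). Lithium–iodine exchange or incomplete alkenyl transfer may occur. The fallback sets out from pent-4-ynal 11 and returns at alcohol 15; it moves the organolithium step ahead of the alkenyl iodide. 11 is protected as 5,5-dimethoxypent-1-yne F8 (HC(OMe)3, TsOH cat., MeOH). Zr-catalysed carboalumination gives the alkenylalane F9, n-BuLi converts it into the lithium alanate F10, and opening of ethylene oxide gives (3E)-7,7-dimethoxy-4-methylhept-3-en-1-ol F11. Mild aqueous acid gives (4E)-7-hydroxy-4-methylhept-4-enal F12, and the Zhao olefination of step 4 applied to F12 gives 15.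

**Further compounds**
F1 | step 8 | (4R)-4-(2,2-dimethoxyethyl)-9-hydroxy-9-methyl-5-methylidenedecanoic acid | OC(=O)CC[C@H](CC(OC)OC)C(=C)CCCC(C)(C)O
F2 | step 8 | 1,3-dioxoisoindolin-2-yl (4R)-4-(2,2-dimethoxyethyl)-9-hydroxy-9-methyl-5-methylidenedecanoate | O=C(CC[C@H](CC(OC)OC)C(=C)CCCC(C)(C)O)ON1C(=O)c2ccccc2C1=O
F3 | step 9 | 5-[(3R)-3-(2,2-dimethoxyethyl)-8-hydroxy-8-methyl-4-methylidenenonyl]-1,5-dimethyl-3-(pyridin-2-yl)-4,5-dihydro-1H-1,2,4-triazole | CN1N=C(c2ccccn2)NC1(C)CC[C@H](CC(OC)OC)C(=C)CCCC(C)(C)O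
F4 | step 9 | (7S)-7-(2,2-dimethoxyethyl)-2-methyl-6-methylidenenon-8-en-2-ol | C=C[C@H](CC(OC)OC)C(=C)CCCC(C)(C)O
F5 | step 9 | (3S)-3-ethenyl-8-hydroxy-8-methyl-4-methylidenenonanal | C=C[C@H](CC=O)C(=C)CCCC(C)(C)O
F6 | step 9 | methyl (2Z,5S)-5-ethenyl-10-hydroxy-2-[(3E,7Z)-8-iodo-4-methylnona-3,7-dien-1-yl]-10-methyl-6-methylideneundec-2-enoate | COC(=O)/C(CC/C=C(\C)CC/C=C(\I)C)=C\C[C@@H](C=C)C(=C)CCCC(C)(C)O
F7 | step 9 | methyl (2Z,5R)-5-{2-[bis(3-methylbutan-2-yl)boranyl]ethyl}-10-hydroxy-2-[(3E,7Z)-8-iodo-4-methylnona-3,7-dien-1-yl]-10-methyl-6-methylideneundec-2-enoate | COC(=O)/C(CC/C=C(\C)CC/C=C(\I)C)=C\C[C@@H](CCB(C(C)C(C)C)C(C)C(C)C)C(=C)CCCC(C)(C)O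
F8 | step 5 | 5,5-dimethoxypent-1-yne | C#CCCC(OC)OC
F9 | step 5 | [(1E)-5,5-dimethoxy-2-methylpent-1-en-1-yl]dimethylalane | C[Al](C)/C=C(\C)CCC(OC)OC
F10 | step 5 | lithium butyl[(1E)-5,5-dimethoxy-2-methylpent-1-en-1-yl]dimethylalanate | [Li+].CCCC[Al-](C)(C)/C=C(\C)CCC(OC)OC
F11 | step 5 | (3E)-7,7-dimethoxy-4-methylhept-3-en-1-ol | OCC/C=C(\C)CCC(OC)OC
F12 | step 5 | (4E)-7-hydroxy-4-methylhept-4-enal | OCC/C=C(\C)CCC=O
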